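Everything rests on building ring A of the 6''-linked flavanone (unit 2, double-primed locants) last. That ring carries OH at C5'', the C3' aryl of unit 1 at C6'' and OMe at C7'', the array a vinylketene/alkoxyalkyne benzannulation produces. One neutral photochemical operation joins an (S)-dihydropyranone diazoketone (future ring C of unit 2) to an intact (S)-flavanone carrying a methoxyethynyl group at C3', forming C8''–C8a'', C5''–C6'', C7''–C8'' and C4a''–C5'' and thus the hindered biaryl bond without cross-coupling. Both stereocentres are set beforehand by asymmetric catalysis; hydrogenolysis of two benzyl ethers finishes the synthesis.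

Key step: step 10

Assumption: the C3'–C6'' biaryl axis (flanked by OMe, OH and OMe) is treated as not being a stereo element, since the target structure defines none. Unit 1 is the 4'-methoxy flavanone (plain and single-primed locants); unit 2 carries double- and triple-primed locants.

**Route**

Step 1
Reactants: 1 2',6'-dihydroxy-4'-methoxyacetophenone
Product: 2 1-[2-(benzyloxy)-6-hydroxy-4-methoxyphenyl]ethan-1-one
Conditions: BnBr (1.05 equiv), K2CO3, acetone, reflux
Reagents that add atoms: benzyl bromide, BrCc1ccccc1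
Why: Williamson ether synthesis on a symmetrical diphenol; after the first O-alkylation the remaining hydroxyl is locked in a hydrogen bond to the acetyl carbonyl and is much less nucleophilic, so mono-benzylation is expected.

Step 2
Reactants: 2 1-[2-(benzyloxy)-6-hydroxy-4-methoxyphenyl]ethan-1-one; 3 3-iodo-4-methoxybenzaldehyde
Product: 4 (E)-1-[2-(benzyloxy)-6-hydroxy-4-methoxyphenyl]-3-(3-iodo-4-methoxyphenyl)prop-2-en-1-one
Conditions: KOH, EtOH–H2O, 0 °C to rt; then AcOH
Reagents that add atoms: none
Why: Claisen–Schmidt condensation of the methyl ketone enolate with a non-enolisable aryl aldehyde followed by E1cB dehydration gives the (E)-enone, and the 2'-phenoxide keeps the open chalcone form until the cold acidification.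

Step 3
Reactants: 4 (E)-1-[2-(benzyloxy)-6-hydroxy-4-methoxyphenyl]-3-(3-iodo-4-methoxyphenyl)prop-2-en-1-one
Product: 5 (2S)-5-(benzyloxy)-2-(3-iodo-4-methoxyphenyl)-7-methoxychroman-4-one
Conditions: 9-epi-quinine- or 9-epi-quinidine-derived N-[3,5-bis(trifluoromethyl)phenyl]thiourea (10 mol%; the pseudoenantiomer that gives the (2S) product), toluene, −20 °C
Reagents that add atoms: none
Why: Organocatalytic enantioselective intramolecular oxa-Michael addition, in which the thiourea binds the enone carbonyl and the quinuclidine nitrogen activates the phenol so that oxygen adds to one enantiotopic face of the β-carbon and sets C2 as (S) under catalyst control; the sense is to be checked in the first run, and the 6'-benzyloxy group, by twisting the carbonyl out of the arene plane, should make closure fast and favourable.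

Step 4
Reactants: 6 2-chloro-1,1-dimethoxyethane
Product: 8 tributyl(methoxyethynyl)stannane, via lithium methoxyacetylide 7 (not isolated)
Conditions: Et2NH, n-BuLi (3.1 equiv LiNEt2), THF, 0 °C; then Bu3SnCl, −78 °C to rt; distillation
Reagents that add atoms: tributyltin chloride, CCCC[Sn](Cl)(CCCC)CCCC; n-butyllithium, [Li]CCCC (lithium of 7 only)
Why: Two successive amide-base eliminations (loss of methoxide, then of chloride) and deprotonation give the lithium alkoxyacetylide, which is stannylated at carbon by nucleophilic substitution at tin.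

Step 5
Reactants: 5 (2S)-5-(benzyloxy)-2-(3-iodo-4-methoxyphenyl)-7-methoxychroman-4-one; 8 tributyl(methoxyethynyl)stannane
Product: 9 (2S)-5-(benzyloxy)-7-methoxy-2-[4-methoxy-3-(methoxyethynyl)phenyl]chroman-4-one
Conditions: Pd(PPh3)4 (5 mol%), toluene, 60 °C; filtration through neutral alumina, MeCN–hexane partition
Reagents that add atoms: none
Why: Stille cross-coupling (oxidative addition of zerovalent palladium into the aryl C–I bond, fast alkynyl transfer from tin, reductive elimination) under neutral, base-free conditions that should spare both the C2 stereocentre and the acid-sensitive ynol ether.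

Step 6
Reactants: 10 ethyl 2,4-dioxopentanoate
Product: 11 ethyl (2Z)-2,4-bis(trimethylsilyloxy)penta-2,4-dienoate
Conditions: TMSOTf (2.2 equiv), Et3N (2.5 equiv), Et2O, 0 °C to rt; used crude
Reagents that add atoms: trimethylsilyl trifluoromethanesulfonate, C[Si](C)(C)OS(=O)(=O)C(F)(F)F
Why: Double O-silylation by soft enolisation traps the C2 enol and the methyl ketone enolate, the standard way to 1,3-bis(silyloxy)dienes from 1,3-dicarbonyl compounds (the enol ether geometry is assumed and is without consequence).

Step 7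
Reactants: 11 ethyl (2Z)-2,4-bis(trimethylsilyloxy)penta-2,4-dienoate; 12 4-(benzyloxy)benzaldehyde
Product: 14 ethyl (2S)-2-[4-(benzyloxy)phenyl]-4-oxo-3,4-dihydro-2H-pyran-6-carboxylate, via aldol adduct 13 (not isolated)
Conditions: Ti(OiPr)4 (20 mol%), (S)-BINOL (20 mol%), 4 Å molecular sieves, THF, −78 to −20 °C; then TFA (cat.), CH2Cl2, 0 °C
Reagents that add atoms: none
Why: Enantioselective vinylogous Mukaiyama aldol addition of the terminal CH2 of the diene to the aldehyde bound to the BINOL complex of tetravalent titanium, the (S)-ligand being expected by analogy with its usual preference for aromatic aldehydes to expose the Si face and give the (S)-carbinol; brief cold acid then removes silicon, the δ-hydroxyl adds to the C2 ketone and water is lost to the vinylogous ester (cyclodehydration) without touching the carbinol centre.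

Step 8
Reactants: 14 ethyl (2S)-2-[4-(benzyloxy)phenyl]-4-oxo-3,4-dihydro-2H-pyran-6-carboxylate
Product: 16 (2S)-2-[4-(benzyloxy)phenyl]-4-oxo-3,4-dihydro-2H-pyran-6-carboxylic acid, via trimethylstannyl ester 15 (not isolated)
Conditions: Me3SnOH (3 equiv), ClCH2CH2Cl, 70 °C; then 0.5 M aq HCl, 0 °C
Reagents that add atoms: trimethyltin hydroxide, C[Sn](C)(C)O
Why: Near-neutral ester cleavage by acyl substitution with trimethyltin hydroxide at the activated α-alkoxyacrylate ester, chosen because hydroxide or alkoxide would open the dihydropyranone by E1cB elimination and racemise C2.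

Step 9
Reactants: 16 (2S)-2-[4-(benzyloxy)phenyl]-4-oxo-3,4-dihydro-2H-pyran-6-carboxylic acid
Product: 18 (2S)-2-[4-(benzyloxy)phenyl]-6-(diazoacetyl)-2,3-dihydro-4H-pyran-4-one, via acid chloride 17 (not isolated)
Conditions: Me2C=C(Cl)NMe2, CH2Cl2, 0 °C to rt; then TMSCHN2 (2 equiv), MeCN–THF, 0 °C; dark
Reagents that add atoms: (trimethylsilyl)diazomethane, C[Si](C)(C)C=[N+]=[N-]; 1-chloro-N,N,2-trimethylprop-1-en-1-amine, CC(C)=C(Cl)N(C)C (chlorine of 17 only)
Why: Acid chloride formation with an α-chloroenamine under neutral conditions, then C-acylation of the silyl diazomethane (Arndt–Eistert-type diazoketone synthesis), in which chloride removes silicon from the acylated diazonium intermediate so that no HCl is released.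

Step 10
Reactants: 18 (2S)-2-[4-(benzyloxy)phenyl]-6-(diazoacetyl)-2,3-dihydro-4H-pyran-4-one; 9 (2S)-5-(benzyloxy)-7-methoxy-2-[4-methoxy-3-(methoxyethynyl)phenyl]chroman-4-one
Product: 23 (2S)-5-(benzyloxy)-2-{3-[(2S)-2-[4-(benzyloxy)phenyl]-5-hydroxy-7-methoxy-4-oxochroman-6-yl]-4-methoxyphenyl}-7-methoxychroman-4-one, via vinylketene 19 (not isolated), via cyclobutenone 20 (not isolated), via dienylketene 21 (not isolated), via cyclohexadienone 22 (not isolated)
Conditions: 9 (1.0 equiv), 18 (1.5 equiv), hν (405 nm LED), degassed ClCH2CH2Cl, 20 °C; then 80 °C, dark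
Reagents that add atoms: none
Why: Light absorbed in the long-wavelength band of 18 expels N2 and pyranone C6 migrates to the diazo carbon (photochemical Wolff rearrangement), giving vinylketene 19 with the ketene conjugated to the C5=C6 enol-ether double bond; ynol ether 9 adds across the ketene C=C in a (2+2) cycloaddition, its nucleophilic aryl-bearing carbon bonding to the ketene carbonyl carbon, and cyclobutenone 20 opens by reversible 4π electrocyclisation to dienylketene 21. Ring A of unit 2 is then closed by a thermal 6π electrocyclisation (disrotatory) in which the ketene carbon bonds to the nucleophilic pyranone C5, and dienone 22 tautomerises to the hydrogen-bonded C5'' phenol 23. The sequence is the Danheiser benzannulation in its diazoketone variant, established for vinyl and aryl diazomethyl ketones with alkoxy- and siloxyalkynes; the dihydropyranone-embedded vinylketene is the untested element. No stereocentre is created (C4 of 20 and C4a'' of 22 are transient and unspecified), and the neutral, base-free cascade should leave both (S) centres untouched. The selectivity needed is regiochemical (aryl at C6'' beside the new hydroxyl, methoxy at C7''); it is secured by the polarisation of the ynol ether, whose carbon remote from oxygen is the nucleophilic terminus, and by the fact that only the C5=C6 double bond can take part in the 6π closure. Irradiation at 405 nm is chosen because the chromanone chromophores of 9 and 23 should be transparent there, which avoids light-induced opening of the flavanone rings, and the dark thermal stage completes the 4π and 6π steps.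

Step 11
Reactants: 23 (2S)-5-(benzyloxy)-2-{3-[(2S)-2-[4-(benzyloxy)phenyl]-5-hydroxy-7-methoxy-4-oxochroman-6-yl]-4-methoxyphenyl}-7-methoxychroman-4-one
Product: 24 (2S)-5-hydroxy-2-{3-[(2S)-5-hydroxy-2-(4-hydroxyphenyl)-7-methoxy-4-oxochroman-6-yl]-4-methoxyphenyl}-7-methoxychroman-4-one (CNP0150873.1)
Conditions: H2 (1 atm), 10% Pd/C, EtOAc–THF, rt
Reagents that add atoms: none
Why: Catalytic hydrogenolysis of the two aryl benzyl ethers; in neutral EtOAc at 1 atm these O-benzyl bonds should cleave much faster than the cyclic benzylic C2–O bonds or the electron-rich aryl ketones, so both chromanone rings and both (S) centres are retained.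

**Compound list**

1 | 2',6'-dihydroxy-4'-methoxyacetophenone | COc1cc(O)c(C(C)=O)c(O)c1 | starting material
2 | 1-[2-(benzyloxy)-6-hydroxy-4-methoxyphenyl]ethan-1-one | COc1cc(O)c(C(C)=O)c(OCc2ccccc2)c1 | intermediate
3 | 3-iodo-4-methoxybenzaldehyde | COc1ccc(C=O)cc1I | starting material
4 | (E)-1-[2-(benzyloxy)-6-hydroxy-4-methoxyphenyl]-3-(3-iodo-4-methoxyphenyl)prop-2-en-1-one | COc1cc(O)c(C(=O)/C=C/c2ccc(OC)c(I)c2)c(OCc2ccccc2)c1 | intermediate
5 | (2S)-5-(benzyloxy)-2-(3-iodo-4-methoxyphenyl)-7-methoxychroman-4-one | COc1ccc(cc1I)[C@@H]1CC(=O)c2c(OCc3ccccc3)cc(OC)cc2O1 | intermediate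
6 | 2-chloro-1,1-dimethoxyethane | COC(CCl)OC | starting material
7 | lithium methoxyacetylide (formed in situ) | COC#C[Li] | intermediate
8 | tributyl(methoxyethynyl)stannane | CCCC[Sn](CCCC)(CCCC)C#COC | intermediate
9 | (2S)-5-(benzyloxy)-7-methoxy-2-[4-methoxy-3-(methoxyethynyl)phenyl]chroman-4-one | COC#Cc1cc(ccc1OC)[C@@H]1CC(=O)c2c(OCc3ccccc3)cc(OC)cc2O1 | intermediate
10 | ethyl 2,4-dioxopentanoate | CCOC(=O)C(=O)CC(C)=O | starting material
11 | ethyl (2Z)-2,4-bis(trimethylsilyloxy)penta-2,4-dienoate | CCOC(=O)/C(O[Si](C)(C)C)=C/C(=C)O[Si](C)(C)C | intermediate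
12 | 4-(benzyloxy)benzaldehyde | O=Cc1ccc(OCc2ccccc2)cc1 | starting material
13 | ethyl (6S)-6-[4-(benzyloxy)phenyl]-6-hydroxy-2,4-dioxohexanoate (aldol adduct after loss of silicon, formed in situ, drawn as the diketo form) | CCOC(=O)C(=O)CC(=O)C[C@H](O)c1ccc(OCc2ccccc2)cc1 | intermediate
14 | ethyl (2S)-2-[4-(benzyloxy)phenyl]-4-oxo-3,4-dihydro-2H-pyran-6-carboxylate | CCOC(=O)C1=CC(=O)C[C@@H](c2ccc(OCc3ccccc3)cc2)O1 | intermediate
15 | trimethylstannyl (2S)-2-[4-(benzyloxy)phenyl]-4-oxo-3,4-dihydro-2H-pyran-6-carboxylate (formed in situ) | C[Sn](C)(C)OC(=O)C1=CC(=O)C[C@@H](c2ccc(OCc3ccccc3)cc2)O1 | intermediate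
16 | (2S)-2-[4-(benzyloxy)phenyl]-4-oxo-3,4-dihydro-2H-pyran-6-carboxylic acid | OC(=O)C1=CC(=O)C[C@@H](c2ccc(OCc3ccccc3)cc2)O1 | intermediate
17 | (2S)-2-[4-(benzyloxy)phenyl]-4-oxo-3,4-dihydro-2H-pyran-6-carbonyl chloride (formed in situ) | ClC(=O)C1=CC(=O)C[C@@H](c2ccc(OCc3ccccc3)cc2)O1 | intermediate
18 | (2S)-2-[4-(benzyloxy)phenyl]-6-(diazoacetyl)-2,3-dihydro-4H-pyran-4-one | [N-]=[N+]=CC(=O)C1=CC(=O)C[C@@H](c2ccc(OCc3ccccc3)cc2)O1 | intermediate
19 | (2S)-2-[4-(benzyloxy)phenyl]-6-(2-oxoethenyl)-2,3-dihydro-4H-pyran-4-one (vinylketene, formed in situ) | O=C=CC1=CC(=O)C[C@@H](c2ccc(OCc3ccccc3)cc2)O1 | intermediate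
20 | 2-{5-[(2S)-5-(benzyloxy)-7-methoxy-4-oxochroman-2-yl]-2-methoxyphenyl}-3-methoxy-4-{(2S)-2-[4-(benzyloxy)phenyl]-4-oxo-3,4-dihydro-2H-pyran-6-yl}cyclobut-2-en-1-one (C4 unspecified, formed in situ) | O=C1C(c2cc(ccc2OC)[C@@H]2CC(=O)c3c(OCc4ccccc4)cc(OC)cc3O2)=C(OC)C1C1=CC(=O)C[C@@H](c2ccc(OCc3ccccc3)cc2)O1 | intermediate
21 | dienylketene from 4π opening of 20: the ketene carbon bears the unit 1 aryl, and the adjacent methoxy-substituted C=CH bond carries the pyranonyl group cis to the ketene-bearing carbon (formed in situ) | O=C=C(c2cc(ccc2OC)[C@@H]2CC(=O)c3c(OCc4ccccc4)cc(OC)cc3O2)/C(OC)=C\C1=CC(=O)C[C@@H](c2ccc(OCc3ccccc3)cc2)O1 | intermediate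
22 | cyclohexa-2,4-dienone tautomer of 23 with C5''=O and H at C4a'' (C4a'' unspecified, formed in situ) | COC1=C(c2cc(ccc2OC)[C@@H]2CC(=O)c3c(OCc4ccccc4)cc(OC)cc3O2)C(=O)C2C(=O)C[C@@H](c3ccc(OCc4ccccc4)cc3)OC2=C1 | intermediate
23 | (2S)-5-(benzyloxy)-2-{3-[(2S)-2-[4-(benzyloxy)phenyl]-5-hydroxy-7-methoxy-4-oxochroman-6-yl]-4-methoxyphenyl}-7-methoxychroman-4-one (5,4'''-di-O-benzyl target) | COc1cc(OCc2ccccc2)c2c(c1)O[C@H](c1ccc(OC)c(-c3c(OC)cc4c(c3O)C(=O)C[C@@H](c3ccc(OCc5ccccc5)cc3)O4)c1)CC2=O | intermediate
24 | (2S)-5-hydroxy-2-{3-[(2S)-5-hydroxy-2-(4-hydroxyphenyl)-7-methoxy-4-oxochroman-6-yl]-4-methoxyphenyl}-7-methoxychroman-4-one (CNP0150873.1) | COc1cc(O)c2c(c1)O[C@H](c1ccc(OC)c(-c3c(OC)cc4c(c3O)C(=O)C[C@@H](c3ccc(O)cc3)O4)c1)CC2=O | target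

**Step count and risk**

Total step count: 11. Longest linear sequence: 6 steps (1, 2, 3, 5, 10, 11; the pyranone branch 6, 7, 8, 9, 10, 11 is equally long).

Steps most likely to fail:

1. Step 10. The push–pull vinylketene may be captured too slowly by the ortho-methoxy aryl ynol ether, so that ketene dimerisation or dipolar cycloaddition of the diazo group to the ynol ether takes over. The cascade may also stall at the cyclobutenone, or stray light absorption may open a chromanone ring. The fallback replaces the annulation by a cross-coupling; it sets out from 5, 1 and 12 and returns at 23. Miyaura borylation of 5 (B2pin2, PdCl2(dppf), KOAc, dioxane, 80 °C) should give (2S)-5-(benzyloxy)-7-methoxy-2-[4-methoxy-3-(4,4,5,5-tetramethyl-1,3,2-dioxaborolan-2-yl)phenyl]chroman-4-one F1. In parallel, Claisen–Schmidt condensation of 1 with 12 should give (E)-3-[4-(benzyloxy)phenyl]-1-(2,6-dihydroxy-4-methoxyphenyl)prop-2-en-1-one F2. This is closed, by the thiourea catalysis of step 3 (with the pseudoenantiomer chosen for the required face) or by racemic closure and chiral-phase separation, to (2S)-2-[4-(benzyloxy)phenyl]-5-hydroxy-7-methoxychroman-4-one F3. Iodination ortho to the chelated phenol (BnMe3N·ICl2, CaCO3, CH2Cl2–MeOH) should then give (2S)-2-[4-(benzyloxy)phenyl]-5-hydroxy-6-iodo-7-methoxychroman-4-one F4. Suzuki–Miyaura coupling of F1 with F4 (Pd(OAc)2, SPhos, K3PO4, toluene–water, 60 °C) leads to 23. The price is a coupling at the doubly ortho-substituted C6'' and exposure of both flavanones to mild base.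

2. Step 3. Facial discrimination in the oxa-Michael closure may be insufficient, or enantiopurity may erode through reversible retro-Michael opening under the amine catalyst. The fallback is resolution instead of asymmetric catalysis; it sets out from 4 and returns at 5. Closure of 4 with NaOAc in refluxing EtOH should give racemic 5-(benzyloxy)-2-(3-iodo-4-methoxyphenyl)-7-methoxychroman-4-one F5. Its enantiomers are separated by preparative supercritical-fluid chromatography on an amylose tris(3,5-dimethylphenylcarbamate) phase, and the (S) isomer is 5.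

3. Step 7. The ester-bearing diene may turn over poorly or with low enantioselectivity, and the p-alkoxybenzylic carbinol may ionise during the acid cyclodehydration. The fallback sets the carbinol first and builds the diketoester afterwards; it sets out from 12 and returns at 14. A direct aldol reaction of 12 with acetone under a D-proline-derived amide catalyst should give (4S)-4-[4-(benzyloxy)phenyl]-4-hydroxybutan-2-one F6. Silylation (TBSCl, imidazole, DMF) gives (4S)-4-[4-(benzyloxy)phenyl]-4-(tert-butyldimethylsilyloxy)butan-2-one F7. Claisen condensation of its kinetic methyl enolate with diethyl oxalate (LiHMDS, THF, −78 °C) gives ethyl (6S)-6-[4-(benzyloxy)phenyl]-6-(tert-butyldimethylsilyloxy)-2,4-dioxohexanoate F8. Desilylation and cyclodehydration (aq HF, MeCN, then PPTS) deliver 14.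

Further compounds
F1 | step 10 | (2S)-5-(benzyloxy)-7-methoxy-2-[4-methoxy-3-(4,4,5,5-tetramethyl-1,3,2-dioxaborolan-2-yl)phenyl]chroman-4-one | COc1ccc(cc1B1OC(C)(C)C(C)(C)O1)[C@@H]1CC(=O)c2c(OCc3ccccc3)cc(OC)cc2O1
F2 | step 10 | (E)-3-[4-(benzyloxy)phenyl]-1-(2,6-dihydroxy-4-methoxyphenyl)prop-2-en-1-one | COc1cc(O)c(C(=O)/C=C/c2ccc(OCc3ccccc3)cc2)c(O)c1
F3 | step 10 | (2S)-2-[4-(benzyloxy)phenyl]-5-hydroxy-7-methoxychroman-4-one | COc1cc(O)c2C(=O)C[C@@H](c3ccc(OCc4ccccc4)cc3)Oc2c1
F4 | step 10 | (2S)-2-[4-(benzyloxy)phenyl]-5-hydroxy-6-iodo-7-methoxychroman-4-one | COc1cc2O[C@H](c3ccc(OCc4ccccc4)cc3)CC(=O)c2c(O)c1I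
F5 | step 3 | racemic 5-(benzyloxy)-2-(3-iodo-4-methoxyphenyl)-7-methoxychroman-4-one | COc1ccc(cc1I)C1CC(=O)c2c(OCc3ccccc3)cc(OC)cc2O1
F6 | step 7 | (4S)-4-[4-(benzyloxy)phenyl]-4-hydroxybutan-2-one | CC(=O)C[C@H](O)c1ccc(OCc2ccccc2)cc1
F7 | step 7 | (4S)-4-[4-(benzyloxy)phenyl]-4-(tert-butyldimethylsilyloxy)butan-2-one | CC(=O)C[C@H](O[Si](C)(C)C(C)(C)C)c1ccc(OCc2ccccc2)cc1
F8 | step 7 | ethyl (6S)-6-[4-(benzyloxy)phenyl]-6-(tert-butyldimethylsilyloxy)-2,4-dioxohexanoate | CCOC(=O)C(=O)CC(=O)C[C@H](O[Si](C)(C)C(C)(C)C)c1ccc(OCc2ccccc2)cc1
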